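## Retrosynthetic overview

1. Feature (benzofuran numbering, primes for ring B): ring A (C3a, C4, C5, C6, C7, C7a) carries oxygen on C7a and C6, a methyl group on C4, and C3 with ring B on C3a. Oxygen on every second carbon marks a linear chain Ar–C3(O)–C3aH2–C7a(O)–C7H2–C6(O)–C5H2–C4(O)–CH3 closed between C3a and C4.
2. Endgame: the three phenols come from methyl ethers. The furan ring (O1, C2, C3, C3a, C7a) is cut at C2=C3 to a 2-acyloxybenzophenone (reductive keto ester coupling), and O1–C2 is cut to methyl succinyl chloride.
3. Ring A: the benzophenone is cut at C3a–C4 to the tetraketone, which is stored as a 2-(aroylmethyl)-6-methyl-4-pyranone and released by hydroxide only when it is to cyclize.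
4. Pyranone: C3–C3a comes from acylating laterally lithiated 2,6-dimethyl-4-pyranone with methyl 3,5-dimethoxy-2,4-dimethylbenzoate. That ester is made from 3,5-dimethoxy-4-methylbenzoic acid by esterification, bromination and Suzuki methylation.
5. Order of rings: ring B is bought, ring A forms in step 5, and the furan ring forms in step 8.

Key step: step 5

Assumption: the SMILES carries no stereodescriptor, so the hindered C3–C1' biaryl axis is treated as configurationally undefined and no atropisomer control is attempted.

## Route

Step 1
Reactants: 1 3,5-dimethoxy-4-methylbenzoic acid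
Product: 2 methyl 3,5-dimethoxy-4-methylbenzoate
Conditions: MeOH, H2SO4 (cat.), reflux
Reagents that add atoms: methanol, CO
Why: Fischer esterification of a benzoic acid without ortho substituents, driven by methanol as solvent.

Step 2
Reactants: 2 methyl 3,5-dimethoxy-4-methylbenzoate
Product: 3 methyl 2-bromo-3,5-dimethoxy-4-methylbenzoate
Conditions: NBS (1.0 equiv), MeCN, 0 °C → rt, dark
Reagents that add atoms: N-bromosuccinimide, O=C1CCC(=O)N1Br
Why: Electrophilic aromatic bromination, in which the equivalent positions C2 and C6 each lie ortho to one methoxy group and para to the other, so one equivalent of NBS in a polar solvent should give the monobromide without radical attack on the methyl group, and the halide handle avoids an ortho-formyl benzoate, whose reduction tends to end at the phthalide.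

Step 3
Reactants: 3 methyl 2-bromo-3,5-dimethoxy-4-methylbenzoate
Product: 4 methyl 3,5-dimethoxy-2,4-dimethylbenzoate
Conditions: MeB(OH)2 (2 equiv), Pd(OAc)2 (cat.), SPhos (cat.), K3PO4, toluene/H2O, 100 °C
Reagents that add atoms: methylboronic acid, CB(O)O
Why: Suzuki–Miyaura methylation, in which the ortho ester speeds oxidative addition, the bulky biaryl phosphine handles the di-ortho-substituted bromide, and the methyl ester should survive the biphasic phosphate base.

Step 4
Reactants: 4 methyl 3,5-dimethoxy-2,4-dimethylbenzoate; 5 2,6-dimethyl-4H-pyran-4-one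
Product: 7 2-[2-(3,5-dimethoxy-2,4-dimethylphenyl)-2-oxoethyl]-6-methyl-4H-pyran-4-one, via lithium dienolate 6 (not isolated)
Conditions: 5 (2.2 equiv), LiHMDS (2.2 equiv), THF, -78 °C; then 4, -78 → 0 °C; 1 M HCl
Reagents that add atoms: LiHMDS, [Li+].C[Si](C)(C)[N-][Si](C)(C)C (supplies the lithium of 6 only; nothing of it stays in 7)
Why: Lateral (vinylogous) deprotonation gives a dienolate that reacts at its exocyclic carbon so that the pyranone is restored, the Claisen-type acylation of the non-enolizable ester is pulled forward when the second equivalent of 6 deprotonates the acidic product, and LiHMDS is too weak a base to metalate the ortho-toluate methyl group of 4.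

Step 5
Reactants: 7 2-[2-(3,5-dimethoxy-2,4-dimethylphenyl)-2-oxoethyl]-6-methyl-4H-pyran-4-one
Product: 9 (2,4-dihydroxy-6-methylphenyl)(3,5-dimethoxy-2,4-dimethylphenyl)methanone, via tetraketone 8 (not isolated)
Conditions: 2 M aq KOH/MeOH, 60 °C, Ar; then 2 M HCl, 0 °C
Reagents that add atoms: water, O (enters as hydroxide on the way to 8 and is lost again on aromatization)
Why: Hydroxide adds in conjugate fashion to the methyl-bearing pyranone carbon (C4 of the target), the hemiketal opens with the ring oxygen leaving as the C7a enolate, and tetraketone 8 is released as its polyenolate only at this point. The enolate carbon C3a, flanked by the aroyl carbonyl C3 and the C7a carbonyl, adds to the terminal methyl ketone C4 in a 6-exo-trig aldol closure that forms the C3a–C4 bond and ring A, and loss of water followed by enolization at C6 and C7a makes the sequence irreversible, so that 9 is an isomer of 7. The closest known reaction type is the base-induced opening of 4-pyranones to poly-β-carbonyl chains and the aldol aromatization of 1-aryl-1,3,5,7-tetraketones and 3,5,7-triketo esters to 2,4-dihydroxy-6-methylphenyl ketones and orsellinates. No stereocenter is formed. The step needs regioselectivity among three possible six-membered closures, namely C3a on C4 (wanted), C5 on the aryl ketone C3, and the terminal CH3 on C7a. Since the aldol additions are reversible and aromatization decides, the outcome should follow the electrophile: C4 is an unhindered, unconjugated methyl ketone, C3 is conjugated with ring B, is screened by the ortho methyl group on C2' and would give a crowded tertiary carbinol next to the acetyl-bearing C5 (the methoxy groups sit meta to C3 and give no electronic help), and the CH3 closure asks the least acidic carbon to attack a carbonyl that is enolized from both sides.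

Step 6
Reactants: 9 (2,4-dihydroxy-6-methylphenyl)(3,5-dimethoxy-2,4-dimethylphenyl)methanone
Product: 10 (2-hydroxy-4-methoxy-6-methylphenyl)(3,5-dimethoxy-2,4-dimethylphenyl)methanone
Conditions: MeI (1.05 equiv), K2CO3 (1.1 equiv), acetone, rt → 40 °C
Reagents that add atoms: iodomethane, CI
Why: Williamson etherification under weak base, in which the free and more acidic hydroxyl para to the ketone (C6-OH of the target) reacts while the ortho hydroxyl is held in a hydrogen bond to the carbonyl and shielded by the aroyl group, as in the standard monoalkylation of 2,4-dihydroxybenzophenones.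

Step 7
Reactants: 10 (2-hydroxy-4-methoxy-6-methylphenyl)(3,5-dimethoxy-2,4-dimethylphenyl)methanone; 11 methyl 4-chloro-4-oxobutanoate (methyl succinyl chloride)
Product: 12 2-(3,5-dimethoxy-2,4-dimethylbenzoyl)-5-methoxy-3-methylphenyl methyl butanedioate
Conditions: Et3N, DMAP (cat.), CH2Cl2, 0 °C → rt
Reagents that add atoms: none
Why: DMAP-catalysed O-acylation through the acylpyridinium ion overcomes the hydrogen bond of the chelated phenol, and the mild amine base should not start an aldol of the new ester α-CH2 on the ketone (coumarin formation).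

Step 8
Reactants: 12 2-(3,5-dimethoxy-2,4-dimethylbenzoyl)-5-methoxy-3-methylphenyl methyl butanedioate
Product: 13 methyl 3-[3-(3,5-dimethoxy-2,4-dimethylphenyl)-6-methoxy-4-methyl-1-benzofuran-2-yl]propanoate
Conditions: TiCl3 (6 equiv), Zn dust (12 equiv), THF, reflux, 2 h; then 12 added slowly, reflux, Ar; filtration through silica
Reagents that add atoms: none
Why: Intramolecular McMurry-type keto ester coupling, the established low-valent titanium route from 2-acyloxybenzophenones to 2-alkyl-3-arylbenzofurans, in which electron transfer to the easily reduced diaryl ketone gives a titanium-bound ketyl that adds to the aryl ester carbonyl in a five-membered closure, deoxygenation gives the aromatic furan with the C2=C3 bond, and the remote methyl ester, which could only close an eight-membered ring, should stay untouched.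

Step 9
Reactants: 13 methyl 3-[3-(3,5-dimethoxy-2,4-dimethylphenyl)-6-methoxy-4-methyl-1-benzofuran-2-yl]propanoate
Product: 14 talarominine A (methyl 3-[3-(3,5-dihydroxy-2,4-dimethylphenyl)-6-hydroxy-4-methyl-1-benzofuran-2-yl]propanoate)
Conditions: BBr3 (6 equiv), CH2Cl2, -78 → 0 °C; MeOH quench, then 50 °C, 1 h
Reagents that add atoms: none
Why: Lewis-acid cleavage of aryl methyl ethers, in which BBr3 binds each ether oxygen and bromide removes the methyl group by SN2, the aliphatic methyl ester is cleaved far more slowly at or below 0 °C, and the HBr/MeOH generated by the quench would return any acid that had formed to the ester by Fischer esterification.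

## Compound list

1 | 3,5-dimethoxy-4-methylbenzoic acid | COc1cc(C(=O)O)cc(OC)c1C | starting material
2 | methyl 3,5-dimethoxy-4-methylbenzoate | COC(=O)c1cc(OC)c(C)c(OC)c1 | intermediate
3 | methyl 2-bromo-3,5-dimethoxy-4-methylbenzoate | COC(=O)c1cc(OC)c(C)c(OC)c1Br | intermediate
4 | methyl 3,5-dimethoxy-2,4-dimethylbenzoate | COC(=O)c1cc(OC)c(C)c(OC)c1C | intermediate
5 | 2,6-dimethyl-4H-pyran-4-one | CC1=CC(=O)C=C(C)O1 | starting material
6 | lithium 2-methyl-6-methylidene-6H-pyran-4-olate (lithium dienolate of 5) | [Li+].C=C1C=C([O-])C=C(C)O1 | intermediate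
7 | 2-[2-(3,5-dimethoxy-2,4-dimethylphenyl)-2-oxoethyl]-6-methyl-4H-pyran-4-one | CC1=CC(=O)C=C(CC(=O)c2cc(OC)c(C)c(OC)c2C)O1 | intermediate
8 | 1-(3,5-dimethoxy-2,4-dimethylphenyl)octane-1,3,5,7-tetraone | CC(=O)CC(=O)CC(=O)CC(=O)c1cc(OC)c(C)c(OC)c1C | intermediate
9 | (2,4-dihydroxy-6-methylphenyl)(3,5-dimethoxy-2,4-dimethylphenyl)methanone | Cc1cc(O)cc(O)c1C(=O)c1cc(OC)c(C)c(OC)c1C | intermediate
10 | (2-hydroxy-4-methoxy-6-methylphenyl)(3,5-dimethoxy-2,4-dimethylphenyl)methanone | Cc1cc(OC)cc(O)c1C(=O)c1cc(OC)c(C)c(OC)c1C | intermediate
11 | methyl 4-chloro-4-oxobutanoate (methyl succinyl chloride) | COC(=O)CCC(=O)Cl | starting material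
12 | 2-(3,5-dimethoxy-2,4-dimethylbenzoyl)-5-methoxy-3-methylphenyl methyl butanedioate | COC(=O)CCC(=O)Oc1cc(OC)cc(C)c1C(=O)c1cc(OC)c(C)c(OC)c1C | intermediate
13 | methyl 3-[3-(3,5-dimethoxy-2,4-dimethylphenyl)-6-methoxy-4-methyl-1-benzofuran-2-yl]propanoate | COC(=O)CCc1oc2cc(OC)cc(C)c2c1-c1cc(OC)c(C)c(OC)c1C | intermediate
14 | talarominine A | COC(=O)CCc1oc2cc(O)cc(C)c2c1-c1cc(O)c(C)c(O)c1C | target

## Step count and risks

Total step count: 9. Longest linear sequence: 9 steps (1 → 14); 5 and 11 are bought.

**Step 5.**
- Risk: In base the pyranone sits as its delocalized enolate and may open slowly. Hot hydroxide may cut the released chain by retro-Claisen cleavage. The chain may also fold in the other register, C5 onto C3.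
- Fallback: the diaryl ketone is assembled by Friedel–Crafts acylation instead of by folding. This sets out from 4 and comes back at 10.
- Saponification of 4 (KOH, aq MeOH, reflux) gives 3,5-dimethoxy-2,4-dimethylbenzoic acid F1.
- F1 is activated as its mixed anhydride with trifluoroacetic anhydride and acylates commercial 3,5-dimethoxytoluene at the position ortho to the methyl group and para to a methoxy group. This gives (2,4-dimethoxy-6-methylphenyl)(3,5-dimethoxy-2,4-dimethylphenyl)methanone F2.
- BCl3 in CH2Cl2 at low temperature then removes only the methyl ether ortho to the ketone, through a six-membered boron chelate, and delivers 10.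

**Step 8.**
- Risk: The crowded diaryl ketone may simply be reduced to the carbinol or the methylene stage. The aryl ester may also be lost to the Lewis-acidic titanium and zinc salts before the C–C bond forms.
- Fallback: the furan ring is closed by an aldol condensation and the side chain is grown afterwards. This sets out from 10 and comes back at 13.
- Alkylation of 10 with methyl bromoacetate (K2CO3, DMF) gives methyl 2-[2-(3,5-dimethoxy-2,4-dimethylbenzoyl)-5-methoxy-3-methylphenoxy]acetate F3.
- NaOMe in MeOH closes F3 by attack of the ester enolate on the ketone and loss of water. The product is methyl 3-(3,5-dimethoxy-2,4-dimethylphenyl)-6-methoxy-4-methyl-1-benzofuran-2-carboxylate F4.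
- LiAlH4 gives [3-(3,5-dimethoxy-2,4-dimethylphenyl)-6-methoxy-4-methyl-1-benzofuran-2-yl]methanol F5, and MnO2 gives 3-(3,5-dimethoxy-2,4-dimethylphenyl)-6-methoxy-4-methyl-1-benzofuran-2-carbaldehyde F6.
- Wittig olefination with Ph3P=CHCO2Me gives methyl (E)-3-[3-(3,5-dimethoxy-2,4-dimethylphenyl)-6-methoxy-4-methyl-1-benzofuran-2-yl]prop-2-enoate F7.
- Hydrogenation of the side-chain alkene (H2, Pd/C, EtOAc) gives 13.

**Step 4.**
- Risk: The delocalized dienolate may add only sluggishly to the ortho-substituted ester. On warming it may be used up by self-condensation of the pyranone or by proton transfer.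
- Fallback: the open chain is acylated as a much stronger nucleophile, and the pyranone stage is skipped. This sets out from 5 and comes back at 8.
- Compound 5 is opened with aqueous Ba(OH)2 to heptane-2,4,6-trione F8.
- Three equivalents of LDA in THF convert F8 into the trilithium trienolate of heptane-2,4,6-trione F9.
- The terminal carbon of F9, used in excess, is aroylated by ester 4 (terminal aroylation of a triketone trianion). This gives tetraketone 8 directly.
- Tetraketone 8 is then closed to 9 under the hydroxide conditions of step 5, so the C3a–C4 aldol is kept.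

## Further compounds

F1 | step 5 | 3,5-dimethoxy-2,4-dimethylbenzoic acid | COc1cc(C(=O)O)c(C)c(OC)c1C
F2 | step 5 | (2,4-dimethoxy-6-methylphenyl)(3,5-dimethoxy-2,4-dimethylphenyl)methanone | Cc1cc(OC)cc(OC)c1C(=O)c1cc(OC)c(C)c(OC)c1C
F3 | step 8 | methyl 2-[2-(3,5-dimethoxy-2,4-dimethylbenzoyl)-5-methoxy-3-methylphenoxy]acetate | COC(=O)COc1cc(OC)cc(C)c1C(=O)c1cc(OC)c(C)c(OC)c1C
F4 | step 8 | methyl 3-(3,5-dimethoxy-2,4-dimethylphenyl)-6-methoxy-4-methyl-1-benzofuran-2-carboxylate | COC(=O)c1oc2cc(OC)cc(C)c2c1-c1cc(OC)c(C)c(OC)c1C
F5 | step 8 | [3-(3,5-dimethoxy-2,4-dimethylphenyl)-6-methoxy-4-methyl-1-benzofuran-2-yl]methanol | OCc1oc2cc(OC)cc(C)c2c1-c1cc(OC)c(C)c(OC)c1C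
F6 | step 8 | 3-(3,5-dimethoxy-2,4-dimethylphenyl)-6-methoxy-4-methyl-1-benzofuran-2-carbaldehyde | O=Cc1oc2cc(OC)cc(C)c2c1-c1cc(OC)c(C)c(OC)c1C
F7 | step 8 | methyl (E)-3-[3-(3,5-dimethoxy-2,4-dimethylphenyl)-6-methoxy-4-methyl-1-benzofuran-2-yl]prop-2-enoate | COC(=O)/C=C/c1oc2cc(OC)cc(C)c2c1-c1cc(OC)c(C)c(OC)c1C
F8 | step 4 | heptane-2,4,6-trione | CC(=O)CC(=O)CC(C)=O
F9 | step 4 | trilithium trienolate of heptane-2,4,6-trione | [Li+].[Li+].[Li+].C=C([O-])C=C([O-])C=C(C)[O-]
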